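1. Whatever happens in a closed flask, the forms of a catalyst add up to what was charged, just as G and Q in the red run add up to 99.7% at 3.00 min.

| flask | Q | D | remark |
|---|---|---|---|
| red | 20 mM | 0.01 mol% | the very flask that is asked about, followed so far |
| flask | 20 mM | 0.01 mol% |  |

red run (percent of the Q charged)

| time / min | G / % | Q / % |
|---|---|---|
| 0.250 | 2.4 | 97.1 |
| 0.333 | 3.6 | 96.5 |
| 0.500 | 4.6 | 95.6 |
| 0.833 | 7.7 | 92.1 |
| 1.33 | 11.6 | 87.8 |
| 2.00 | 16.4 | 83.6 |
| 3.00 | 21.5 | 78.2 |

(each reading ± 0.3 percentage points)

- no earlier run changes the charge of D; that part of a forecast is a guess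

1. factor on the rate of making G when 5.0% of the Q are converted if D is charged twice over
2. factor on the rate when 5.0% of the Q are converted if D is charged at 0.05 mol% instead

2. Write the balance for D, the reagent charged in the smaller amount. Its charge as a concentration is 0.00200 mM, and some share of that is still D.

3. At 5.0% conversion, [Q] is the same for every charge. I therefore assume that the rate follows working [D], the charge times that share. The factor asked for is then the ratio of charges times the ratio of shares.

4. Turn the question round. For the 0.05 mol% factor to fall to 2.2, the share in that flask would have to be 44.0% of the share in the 0.01 mol% flask.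

5. No earlier run changes the charge of D, so that ratio of shares cannot be read from the red run, which shows one flask. I commit to a guess, equal shares at equal conversion: factors of 2 and 5.00.

6. The forecast stands a little lower, at 1.9 (1.4 to 2.2) and 4.4 (2.2 to 5.7): “These runs never vary D, so its order is a guess”.

The flask gives 2.00 and 5.00.

    2 D → E (k = 42000 L mol⁻¹ min⁻¹)
    Q + D → G + D, rate k2*[Q]^2*[D]/(1 + ([Q]/Kh2)^2) (25.0 mM, k = 72000 L² mol⁻² s⁻¹)

In the 0.01 mol% flask, the first half-life of D by its pairing into E is 5.95 min, and 5.0% conversion comes sooner than that, at 0.510 min, when 92.1% of the catalyst is D and 7.90% is E, an off-cycle form. Working [D] there is 0.00184 mM. In the 0.05 mol% flask the share at the same conversion is 92.1%, which makes working [D] 0.00921 mM, or 5.01 times that of the 0.01 mol% flask.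

The readings come from a simulation with constants of no real substance; noise was put on by code.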